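**Retrosynthetic overview**

1. Target ⇐ desilylation and saponification of a bis-silyl diethyl ester; C2=C3 ⇐ Horner–Wadsworth–Emmons olefination of an α,β-epoxy methyl ketone.
2. Only one ring is ever formed, the oxirane. It is closed late by hydroxyl-directed epoxidation of a (Z)-trisubstituted allylic alcohol; the directing carbinol (from (R)-but-3-yn-2-ol) is then oxidised to the ketone.
3. C5–C6 ⇐ Negishi coupling of (2R,3Z)-4-iodopent-3-en-2-ol with a C6–C14 alkylzinc iodide.
4. C9–C10 ⇐ cross-metathesis and hydrogenation of the C10–C14 head alkene with (2S,4E)-2-methylhex-4-en-1-ol; the C7–C8 bond and the C7 centre of the latter ⇐ key Ireland–Claisen [3,3] rearrangement of (R)-but-3-en-2-yl propanoate (1,3-chirality transfer).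
5. Head ⇐ ethyl (S)-3,4-epoxybutanoate (C12 bought) + vinyl Grignard/CuI, then Fráter–Seebach hydroxymethylation (C13 anti to the C12 oxygen).

Assumption: the SMILES is taken literally, i.e. (2E,4S,5R,7S,12R,13R) with the C3 and C6 substituents cis on the oxirane; atoms are numbered C1 (enoic acid carbon) to C14 throughout; TBS = tert-butyldimethylsilyl.

**Route**

Step 1
Reactants: 1 ethyl (S)-3,4-epoxybutanoate
Product: 2 ethyl (R)-3-hydroxyhex-5-enoate
Conditions: CH2=CHMgBr (1.5 equiv), CuI (10 mol %), THF, −40 → −20 °C; then 1 M HCl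
Reagents that add atoms: vinylmagnesium bromide, C=C[Mg]Br
Why: Copper-catalysed Grignard opening of the terminal epoxide (SN2 at the unhindered CH2) extends the chain to C10 without touching the purchased carbinol centre, which becomes (12R).

Step 2
Reactants: 2 ethyl (R)-3-hydroxyhex-5-enoate
Product: 4 ethyl (2R,3R)-3-hydroxy-2-(hydroxymethyl)hex-5-enoate, via dilithium dianion 3 (not isolated)
Conditions: LiN(i-Pr)2 (2.2 equiv), THF, −78 → −20 °C; CH2O (gas, cracked paraformaldehyde), −78 °C; then 1 M HCl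
Reagents that add atoms: formaldehyde, C=O
Why: Fráter–Seebach reaction (aldol of the β-alkoxide ester enolate): in the lithium-chelated dianion formaldehyde attacks the enolate face anti to the allyl-bearing carbinol substituent, so C13 is set anti to the C12 oxygen by the purchased centre.

Step 3
Reactants: 4 ethyl (2R,3R)-3-hydroxy-2-(hydroxymethyl)hex-5-enoate
Product: 5 ethyl (2R,3R)-3-(TBSO)-2-(TBSOCH2)hex-5-enoate
Conditions: t-BuMe2SiOTf (2.4 equiv), 2,6-lutidine, CH2Cl2, −78 → 0 °C
Reagents that add atoms: tert-butyldimethylsilyl triflate, CC(C)(C)[Si](C)(C)OS(=O)(=O)C(F)(F)F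
Why: Double silyl ether formation masks both hydroxyls against the later oxidation, olefination and organometallic steps, and no stereocentre reacts.

Step 4
Reactants: 6 (R)-but-3-yn-2-ol
Product: 7 (R)-but-3-yn-2-yl propanoate
Conditions: EtCOCl, pyridine, CH2Cl2, 0 °C
Reagents that add atoms: propanoyl chloride, CCC(Cl)=O
Why: O-acylation of the secondary propargylic alcohol (esterification with retention at carbon) installs the propanoate whose carbons become C6, C7 and the C7 methyl.

Step 5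
Reactants: 7 (R)-but-3-yn-2-yl propanoate
Product: 8 (R)-but-3-en-2-yl propanoate
Conditions: H2 (1 atm), Pd/CaCO3 poisoned with Pb(OAc)2 (Lindlar catalyst), quinoline, pentane, 20 °C
Reagents that add atoms: none
Why: Lindlar semi-hydrogenation stops at the alkene on the lead-poisoned catalyst and gives the allylic ester needed for the rearrangement without touching the carbinol centre.

Step 6
Reactants: 8 (R)-but-3-en-2-yl propanoate
Product: 11 (2S,4E)-2-methylhex-4-en-1-ol, via silyl ketene acetal 9 (not isolated), via trimethylsilyl ester 10 (not isolated)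
Conditions: LiN(i-Pr)2 (1.1 equiv), THF, −78 °C; Me3SiCl, −78 → 55 °C; then LiAlH4, 0 °C; H2O work-up
Reagents that add atoms: none
Why: Ireland–Claisen rearrangement: LiN(i-Pr)2 in THF gives the ketene acetal with its methyl cis to the allylic oxygen, and the chair [3,3]-sigmatropic transition state with the carbinol methyl equatorial forms the C7–C8 bond, transfers the (R) carbinol configuration to (7S) (about 9:1 expected) and gives the E alkene, after which LiAlH4 reduces the silyl ester in the same flask.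

Step 7
Reactants: 5 ethyl (2R,3R)-3-(TBSO)-2-(TBSOCH2)hex-5-enoate; 11 (2S,4E)-2-methylhex-4-en-1-ol
Product: 12 ethyl (2R,3R,5E,8S)-3-(TBSO)-2-(TBSOCH2)-9-hydroxy-8-methylnon-5-enoate
Conditions: second-generation Grubbs catalyst RuCl2(=CHPh)(PCy3)(H2IMes) (5 mol %), 11 (2.5 equiv), CH2Cl2, 40 °C
Reagents that add atoms: none
Why: Olefin cross-metathesis joins C9 to C10 with loss of volatile propene; the E/Z ratio does not matter because the alkene is hydrogenated next, and no stereocentre is involved.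

Step 8
Reactants: 12 ethyl (2R,3R,5E,8S)-3-(TBSO)-2-(TBSOCH2)-9-hydroxy-8-methylnon-5-enoate
Product: 13 ethyl (2R,3R,8S)-3-(TBSO)-2-(TBSOCH2)-9-hydroxy-8-methylnonanoate
Conditions: H2 (1 atm), Pd/C, EtOAc, 20 °C
Reagents that add atoms: none
Why: Heterogeneous catalytic hydrogenation saturates the only alkene, while the silyl ethers, the ester and the C7, C12 and C13 centres are inert in EtOAc.

Step 9
Reactants: 13 ethyl (2R,3R,8S)-3-(TBSO)-2-(TBSOCH2)-9-hydroxy-8-methylnonanoate
Product: 14 ethyl (2R,3R,8S)-3-(TBSO)-2-(TBSOCH2)-9-iodo-8-methylnonanoate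
Conditions: I2, PPh3, imidazole, CH2Cl2, 0 → 20 °C
Reagents that add atoms: iodine, II
Why: Appel-type iodination converts the primary alcohol into the iodide by SN2 at CH2 and leaves the adjacent C7 centre untouched.

Step 10
Reactants: 6 (R)-but-3-yn-2-ol
Product: 16 (R)-pent-3-yn-2-ol, via dilithium acetylide alkoxide 15 (not isolated)
Conditions: n-BuLi (2.1 equiv), THF, −78 → 0 °C; MeI (1.0 equiv), DMPU, −78 → 20 °C; then 1 M HCl
Reagents that add atoms: iodomethane, CI
Why: In the alkoxide–acetylide dianion the acetylide carbon is by far the better nucleophile, so SN2 methylation gives the internal alkyne and keeps the carbinol configuration.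

Step 11
Reactants: 16 (R)-pent-3-yn-2-ol
Product: 18 (2R,3Z)-4-iodopent-3-en-2-ol, via cyclic alkenylalanate 17 (not isolated)
Conditions: NaAlH2(OCH2CH2OCH3)2, THF, 0 → 20 °C; then I2, THF, −78 → 0 °C; aqueous work-up
Reagents that add atoms: iodine, II
Why: Hydroxyl-directed trans-hydroalumination puts aluminium on the distal alkyne carbon in a five-membered alanate with hydrogen anti to it, and iodinolysis with retention gives the (Z)-iodoalkene with iodine cis to the carbinol carbon.

Step 12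
Reactants: 14 ethyl (2R,3R,8S)-3-(TBSO)-2-(TBSOCH2)-9-iodo-8-methylnonanoate; 18 (2R,3Z)-4-iodopent-3-en-2-ol
Product: 20 ethyl (2R,3R,8S,10Z,12R)-3-(TBSO)-2-(TBSOCH2)-12-hydroxy-8,10-dimethyltridec-10-enoate, via alkylzinc iodide 19 (not isolated)
Conditions: Zn dust, LiCl, THF, 40 °C; then 18 (1.3 equiv), Pd(OAc)2 (2 mol %), SPhos (4 mol %), THF, 20 °C
Reagents that add atoms: none
Why: Zinc insertion into the primary iodide followed by Negishi cross-coupling forms C5–C6 with retention of alkene geometry, so C6 ends cis to C3, and the mild organozinc tolerates the ester and, under the fast Pd/SPhos coupling, the free hydroxyl.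

Step 13
Reactants: 20 ethyl (2R,3R,8S,10Z,12R)-3-(TBSO)-2-(TBSOCH2)-12-hydroxy-8,10-dimethyltridec-10-enoate
Product: 21 ethyl (2R,3R,8S)-3-(TBSO)-2-(TBSOCH2)-9-{(2R,3S)-3-[(1R)-1-hydroxyethyl]-2-methyloxiran-2-yl}-8-methylnonanoate
Conditions: m-CPBA, NaHCO3, CH2Cl2, 0 °C
Reagents that add atoms: m-chloroperbenzoic acid, OOC(=O)c1cccc(Cl)c1
Why: Hydroxyl-directed peracid epoxidation (Prilezhaev/Henbest): the cis C6 substituent forces the carbinol hydrogen into the alkene plane (allylic 1,3-strain), so the hydrogen-bonded peracid attacks the face bearing OH and the threo epoxy alcohol with (4S,5R) forms, the (R) carbinol thus setting both new centres.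

Step 14
Reactants: 21 ethyl (2R,3R,8S)-3-(TBSO)-2-(TBSOCH2)-9-{(2R,3S)-3-[(1R)-1-hydroxyethyl]-2-methyloxiran-2-yl}-8-methylnonanoate
Product: 22 ethyl (2R,3R,8S)-9-[(2R,3R)-3-acetyl-2-methyloxiran-2-yl]-3-(TBSO)-2-(TBSOCH2)-8-methylnonanoate
Conditions: Dess–Martin periodinane, NaHCO3, CH2Cl2, 0 → 20 °C
Reagents that add atoms: none
Why: Dess–Martin oxidation gives the methyl ketone under buffered conditions that neither open the epoxide nor epimerise C4, and removes the directing carbinol centre once it has done its work (the ring descriptor changes from 3S to 3R by sequence rule only).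

Step 15
Reactants: 22 ethyl (2R,3R,8S)-9-[(2R,3R)-3-acetyl-2-methyloxiran-2-yl]-3-(TBSO)-2-(TBSOCH2)-8-methylnonanoate
Product: 23 diethyl (2E,4S,5R,7S,12R,13R)-12-(TBSO)-13-(TBSOCH2)-4,5-epoxy-3,5,7-trimethyltetradec-2-enedioate
Conditions: (EtO)2P(O)CH2CO2Et, NaH, THF, 0 → 45 °C
Reagents that add atoms: triethyl phosphonoacetate, CCOC(=O)CP(=O)(OCC)OCC
Why: Horner–Wadsworth–Emmons olefination of the methyl ketone places the ester trans to the bulkier oxiranyl substituent (2E; the minor 2Z isomer is removed by chromatography), and the weakly basic phosphonate anion leaves the epoxide, the silyl ethers and the other ester untouched.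

Step 16
Reactants: 23 diethyl (2E,4S,5R,7S,12R,13R)-12-(TBSO)-13-(TBSOCH2)-4,5-epoxy-3,5,7-trimethyltetradec-2-enedioate
Product: 25 (2E,4S,5R,7S,12R,13R)-4,5-epoxy-12-hydroxy-13-(hydroxymethyl)-3,5,7-trimethyltetradec-2-enedioic acid, via diol diester 24 (not isolated)
Conditions: Bu4NF/AcOH (1:1), THF, 0 → 20 °C; then LiOH, THF/H2O, 0 → 20 °C; 0.5 M HCl to pH 4, 0 °C
Reagents that add atoms: lithium hydroxide, [Li+].[OH-]
Why: Fluoride desilylation followed by ester saponification (acyl–oxygen cleavage) touches no stereocentre, and keeping the medium basic until a cold, mild acidification protects the acid-labile trisubstituted vinyl epoxide.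

**Compound list**

1 | ethyl (S)-3,4-epoxybutanoate (ethyl 2-[(2S)-oxiran-2-yl]acetate) | CCOC(=O)C[C@H]1CO1 | starting material
2 | ethyl (R)-3-hydroxyhex-5-enoate | CCOC(=O)C[C@H](O)CC=C | intermediate
3 | dilithium dianion of 2 (lithium ester enolate plus lithium alkoxide) | [Li+].[Li+].CCOC([O-])=C[C@H]([O-])CC=C | intermediate
4 | ethyl (2R,3R)-3-hydroxy-2-(hydroxymethyl)hex-5-enoate | CCOC(=O)[C@H](CO)[C@H](O)CC=C | intermediate
5 | ethyl (2R,3R)-3-[(tert-butyldimethylsilyl)oxy]-2-{[(tert-butyldimethylsilyl)oxy]methyl}hex-5-enoate | CCOC(=O)[C@H](CO[Si](C)(C)C(C)(C)C)[C@H](O[Si](C)(C)C(C)(C)C)CC=C | intermediate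
6 | (R)-but-3-yn-2-ol | C[C@@H](O)C#C | starting material
7 | (R)-but-3-yn-2-yl propanoate | CCC(=O)O[C@H](C)C#C | intermediate
8 | (R)-but-3-en-2-yl propanoate | CCC(=O)O[C@H](C)C=C | intermediate
9 | {[(1E)-1-{[(2R)-but-3-en-2-yl]oxy}prop-1-en-1-yl]oxy}trimethylsilane (silyl ketene acetal, methyl cis to the allylic oxygen) | C/C=C(/O[Si](C)(C)C)O[C@H](C)C=C | intermediate
10 | trimethylsilyl (2S,4E)-2-methylhex-4-enoate | C/C=C/C[C@H](C)C(=O)O[Si](C)(C)C | intermediate
11 | (2S,4E)-2-methylhex-4-en-1-ol | C/C=C/C[C@H](C)CO | intermediate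
12 | ethyl (2R,3R,5E,8S)-3-[(tert-butyldimethylsilyl)oxy]-2-{[(tert-butyldimethylsilyl)oxy]methyl}-9-hydroxy-8-methylnon-5-enoate (minor 5Z isomer converges in step 8) | CCOC(=O)[C@H](CO[Si](C)(C)C(C)(C)C)[C@H](O[Si](C)(C)C(C)(C)C)C/C=C/C[C@H](C)CO | intermediate
13 | ethyl (2R,3R,8S)-3-[(tert-butyldimethylsilyl)oxy]-2-{[(tert-butyldimethylsilyl)oxy]methyl}-9-hydroxy-8-methylnonanoate | CCOC(=O)[C@H](CO[Si](C)(C)C(C)(C)C)[C@H](O[Si](C)(C)C(C)(C)C)CCCC[C@H](C)CO | intermediate
14 | ethyl (2R,3R,8S)-3-[(tert-butyldimethylsilyl)oxy]-2-{[(tert-butyldimethylsilyl)oxy]methyl}-9-iodo-8-methylnonanoate | CCOC(=O)[C@H](CO[Si](C)(C)C(C)(C)C)[C@H](O[Si](C)(C)C(C)(C)C)CCCC[C@H](C)CI | intermediate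
15 | dilithium salt of (R)-but-3-yn-2-ol (lithium alkoxide plus lithium acetylide) | [Li+].[Li+].C[C@@H]([O-])C#[C-] | intermediate
16 | (R)-pent-3-yn-2-ol | C[C@@H](O)C#CC | intermediate
17 | sodium (5R)-2,2-bis(2-methoxyethoxy)-3,5-dimethyl-2,5-dihydro-1,2-oxaaluminol-2-uide (cyclic alkenylalanate) | [Na+].C[C@@H]1C=C(C)[Al-](OCCOC)(OCCOC)O1 | intermediate
18 | (2R,3Z)-4-iodopent-3-en-2-ol | C[C@@H](O)/C=C(\I)C | intermediate
19 | [(2S,7R,8R)-7-[(tert-butyldimethylsilyl)oxy]-8-{[(tert-butyldimethylsilyl)oxy]methyl}-9-ethoxy-2-methyl-9-oxononyl]zinc iodide | CCOC(=O)[C@H](CO[Si](C)(C)C(C)(C)C)[C@H](O[Si](C)(C)C(C)(C)C)CCCC[C@H](C)C[Zn]I | intermediate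
20 | ethyl (2R,3R,8S,10Z,12R)-3-[(tert-butyldimethylsilyl)oxy]-2-{[(tert-butyldimethylsilyl)oxy]methyl}-12-hydroxy-8,10-dimethyltridec-10-enoate | CCOC(=O)[C@H](CO[Si](C)(C)C(C)(C)C)[C@H](O[Si](C)(C)C(C)(C)C)CCCC[C@H](C)C/C(C)=C\[C@@H](C)O | intermediate
21 | ethyl (2R,3R,8S)-3-[(tert-butyldimethylsilyl)oxy]-2-{[(tert-butyldimethylsilyl)oxy]methyl}-9-{(2R,3S)-3-[(1R)-1-hydroxyethyl]-2-methyloxiran-2-yl}-8-methylnonanoate | CCOC(=O)[C@H](CO[Si](C)(C)C(C)(C)C)[C@H](O[Si](C)(C)C(C)(C)C)CCCC[C@H](C)C[C@@]1(C)O[C@H]1[C@@H](C)O | intermediate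
22 | ethyl (2R,3R,8S)-9-[(2R,3R)-3-acetyl-2-methyloxiran-2-yl]-3-[(tert-butyldimethylsilyl)oxy]-2-{[(tert-butyldimethylsilyl)oxy]methyl}-8-methylnonanoate | CCOC(=O)[C@H](CO[Si](C)(C)C(C)(C)C)[C@H](O[Si](C)(C)C(C)(C)C)CCCC[C@H](C)C[C@@]1(C)O[C@H]1C(C)=O | intermediate
23 | diethyl (2E,4S,5R,7S,12R,13R)-12-[(tert-butyldimethylsilyl)oxy]-13-{[(tert-butyldimethylsilyl)oxy]methyl}-4,5-epoxy-3,5,7-trimethyltetradec-2-enedioate | CCOC(=O)[C@H](CO[Si](C)(C)C(C)(C)C)[C@H](O[Si](C)(C)C(C)(C)C)CCCC[C@H](C)C[C@@]1(C)O[C@H]1/C(C)=C/C(=O)OCC | intermediate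
24 | diethyl (2E,4S,5R,7S,12R,13R)-4,5-epoxy-12-hydroxy-13-(hydroxymethyl)-3,5,7-trimethyltetradec-2-enedioate | CCOC(=O)[C@H](CO)[C@H](O)CCCC[C@H](C)C[C@@]1(C)O[C@H]1/C(C)=C/C(=O)OCC | intermediate
25 | (2E,4S,5R,7S,12R,13R)-4,5-epoxy-12-hydroxy-13-(hydroxymethyl)-3,5,7-trimethyltetradec-2-enedioic acid (CNP0468463.1) | C/C(=C\C(=O)O)[C@@H]1O[C@]1(C)C[C@@H](C)CCCC[C@@H](O)[C@@H](CO)C(=O)O | target

**Step count**

Total step count: 16.
Longest linear sequence: 11 steps (1, 2, 3, 7, 8, 9, 12, 13, 14, 15, 16). The branch 4, 5, 6 joins at step 7 and is equally long; steps 10 and 11 form a two-step branch that joins at step 12.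

**Three steps most likely to fail, with fallbacks**

Step 2 (Fráter–Seebach hydroxymethylation): aldols of ester dianions with gaseous formaldehyde can stall, over-react or give low mass recovery. The fallback sets out from 2 and replaces the aldol by a C-alkylation with a masked hydroxymethyl cation. The same dianion 3 is alkylated with 4-methoxybenzyl chloromethyl ether (THF, −78 → −20 °C), with the same anti induction, to give ethyl (2R,3R)-3-hydroxy-2-{[(4-methoxyphenyl)methoxy]methyl}hex-5-enoate F1. Oxidative cleavage of the 4-methoxybenzyl ether with DDQ in wet CH2Cl2 then comes back to the route at 4.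

Step 6 (Ireland–Claisen rearrangement and in-flask reduction): the C7 configuration depends on the ketene acetal geometry (about 9:1 expected), and the product is volatile. The fallback sets out from 6 and keeps the sigmatropic bond formation but uses a ketene N,O-acetal whose geometry is fixed by allylic strain. Semi-hydrogenation of 6 (H2, Pd/CaCO3 poisoned with Pb(OAc)2, quinoline) gives (R)-but-3-en-2-ol F2. Heating F2 with 1,1-dimethoxy-N,N-dimethylpropan-1-amine in xylene at 140 °C (Eschenmoser–Claisen) passes through (1Z)-1-{[(2R)-but-3-en-2-yl]oxy}-N,N-dimethylprop-1-en-1-amine F3 and gives (2S,4E)-N,N,2-trimethylhex-4-enamide F4. Reduction of the amide with LiH3BNH2 in THF comes back to the route at 11.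

Step 12 (zinc insertion and Negishi coupling): a β-branched alkylzinc, an ester and a free allylic hydroxyl in one coupling may give protonated alkane or sluggish transmetalation. The fallback sets out from 14 and changes the nucleophile from zinc to boron, which tolerates water and the free hydroxyl. Copper-catalysed borylation of 14 (B2pin2, CuI, PPh3, LiOt-Bu, DMF, 25 °C) gives ethyl (2R,3R,8R)-3-[(tert-butyldimethylsilyl)oxy]-2-{[(tert-butyldimethylsilyl)oxy]methyl}-8-methyl-9-(4,4,5,5-tetramethyl-1,3,2-dioxaborolan-2-yl)nonanoate F5 (8R by sequence rule only; same spatial arrangement). KHF2 in aqueous MeCN converts it into potassium [(2R,7R,8R)-7-[(tert-butyldimethylsilyl)oxy]-8-{[(tert-butyldimethylsilyl)oxy]methyl}-9-ethoxy-2-methyl-9-oxononyl]trifluoroborate F6. Suzuki–Miyaura coupling of F6 with 18 (PdCl2(dppf), Cs2CO3, toluene/H2O, 80 °C) proceeds with retention of the Z geometry and comes back to the route at 20.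

**Further compounds**

F1 | step 2 | ethyl (2R,3R)-3-hydroxy-2-{[(4-methoxyphenyl)methoxy]methyl}hex-5-enoate | CCOC(=O)[C@H](COCc1ccc(OC)cc1)[C@H](O)CC=C
F2 | step 6 | (R)-but-3-en-2-ol | C[C@@H](O)C=C
F3 | step 6 | (1Z)-1-{[(2R)-but-3-en-2-yl]oxy}-N,N-dimethylprop-1-en-1-amine | C/C=C(/N(C)C)O[C@H](C)C=C
F4 | step 6 | (2S,4E)-N,N,2-trimethylhex-4-enamide | C/C=C/C[C@H](C)C(=O)N(C)C
F5 | step 12 | ethyl (2R,3R,8R)-3-[(tert-butyldimethylsilyl)oxy]-2-{[(tert-butyldimethylsilyl)oxy]methyl}-8-methyl-9-(4,4,5,5-tetramethyl-1,3,2-dioxaborolan-2-yl)nonanoate | CCOC(=O)[C@H](CO[Si](C)(C)C(C)(C)C)[C@H](O[Si](C)(C)C(C)(C)C)CCCC[C@H](C)CB1OC(C)(C)C(C)(C)O1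
F6 | step 12 | potassium [(2R,7R,8R)-7-[(tert-butyldimethylsilyl)oxy]-8-{[(tert-butyldimethylsilyl)oxy]methyl}-9-ethoxy-2-methyl-9-oxononyl]trifluoroborate | [K+].CCOC(=O)[C@H](CO[Si](C)(C)C(C)(C)C)[C@H](O[Si](C)(C)C(C)(C)C)CCCC[C@H](C)C[B-](F)(F)F
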